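Ring A is disconnected from a preformed ring C pyranone by a Danheiser benzannulation. The step exploits the C4a=C8a double bond of the pyranone, with hydrogen on C4a, as the vinyl arm of a vinylketene: a 2-diazopropanoyl group on the future C8a delivers C8 with its methyl and C5 with its oxygen, and 1-(triisopropylsiloxy)propyne delivers C6 with its methyl and C7 with its oxygen. One operation forms C8–C8a, C5–C6, C7–C8 and C4a–C5 and closes ring A as a resorcinol with free 5-OH and silylated 7-OH. The precursor is 6-(2-diazopropanoyl)-3-methoxy-2-[3,4,5-tris(benzyloxy)phenyl]pyran-4-one, assembled from comenic acid and 5-bromopyrogallol.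

Key step: step 9

Remarks on the chemistry
- Tribenzylpyrogallol cannot be functionalised cleanly at C5: electrophiles attack C4, and iridium-catalysed C–H borylation would also attack the benzyl rings. Ring B is therefore taken with bromine already in place, as 5-bromobenzene-1,2,3-triol, assumed to be purchasable.
- Diazoethane is not sold; it is generated from N-ethyl-N-nitrosourea and aqueous KOH, and the dried ethereal solution is used at once.
- Monocyclic compounds carry pyranone locants (ring oxygen = 1); from step 9 on, flavone locants are used.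

Step 1
Reactants: 1 comenic acid
Product: 2 6-bromo-5-hydroxy-4-oxo-4H-pyran-2-carboxylic acid
Conditions: Br2 (1.05 equiv), H2O, 0 → 23 °C
Reagents that add atoms: bromine, BrBr
Why: Electrophilic bromination of the enolic 3-hydroxy-4-pyranone should go to C6, the only ring carbon that is both ortho to the hydroxyl and next to the ring oxygen, as in the known halogenation of comenic and kojic acids.

Step 2
Reactants: 2 6-bromo-5-hydroxy-4-oxo-4H-pyran-2-carboxylic acid
Product: 3 methyl 6-bromo-5-methoxy-4-oxo-4H-pyran-2-carboxylate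
Conditions: MeI (3 equiv), K2CO3 (2.5 equiv), DMF, 23 °C
Reagents that add atoms: iodomethane, CI
Why: Williamson etherification of the acidic enol and alkylation of the carboxylate by MeI occur together, installing the future C3 methoxy group and masking the carboxyl in one operation.

Step 3
Reactants: 4 5-bromobenzene-1,2,3-triol
Product: 5 1,2,3-tris(benzyloxy)-5-bromobenzene
Conditions: BnBr (3.5 equiv), K2CO3 (4 equiv), DMF, N2, 23 → 60 °C
Reagents that add atoms: benzyl bromide, BrCc1ccccc1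
Why: Threefold Williamson etherification under inert gas, which protects the oxidation-prone triol while the bromine already marks the carbon para to the central oxygen.

Step 4
Reactants: 5 1,2,3-tris(benzyloxy)-5-bromobenzene
Product: 6 4,4,5,5-tetramethyl-2-[3,4,5-tris(benzyloxy)phenyl]-1,3,2-dioxaborolane
Conditions: B2pin2 (1.2 equiv), PdCl2(dppf) (3 mol %), KOAc (3 equiv), 1,4-dioxane, 90 °C
Reagents that add atoms: bis(pinacolato)diboron, CC1(C)OB(OC1(C)C)B1OC(C)(C)C(C)(C)O1
Why: Miyaura borylation of an unhindered aryl bromide, with KOAc as a base mild enough for the benzyl ethers.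

Step 5
Reactants: 3 methyl 6-bromo-5-methoxy-4-oxo-4H-pyran-2-carboxylate; 6 4,4,5,5-tetramethyl-2-[3,4,5-tris(benzyloxy)phenyl]-1,3,2-dioxaborolane
Product: 7 methyl 5-methoxy-4-oxo-6-[3,4,5-tris(benzyloxy)phenyl]-4H-pyran-2-carboxylate
Conditions: Pd(PPh3)4 (5 mol %), K3PO4 (2 equiv), 1,4-dioxane/H2O (20:1), 70 °C
Reagents that add atoms: none
Why: Suzuki–Miyaura coupling in which the C6–Br bond, a vinylogous acyl bromide, should add readily to zerovalent palladium, while a weak base and little water spare the ester and the pyranone ring.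

Step 6
Reactants: 7 methyl 5-methoxy-4-oxo-6-[3,4,5-tris(benzyloxy)phenyl]-4H-pyran-2-carboxylate
Product: 8 5-methoxy-4-oxo-6-[3,4,5-tris(benzyloxy)phenyl]-4H-pyran-2-carboxylic acid
Conditions: LiOH·H2O (1.2 equiv), THF/H2O, 0 °C; then 1 M HCl to pH 2
Reagents that add atoms: lithium hydroxide (its oxygen becomes the carboxyl OH), [Li+].[OH-]
Why: Saponification of an ester on an electron-poor ring is fast at 0 °C with about one equivalent of hydroxide, so conjugate ring opening of the pyranone should not compete and the ethers stay untouched.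

Step 7
Reactants: 8 5-methoxy-4-oxo-6-[3,4,5-tris(benzyloxy)phenyl]-4H-pyran-2-carboxylic acid
Product: 10 6-(2-diazopropanoyl)-3-methoxy-2-[3,4,5-tris(benzyloxy)phenyl]-4H-pyran-4-one, via acid chloride 9 (not isolated)
Conditions: (COCl)2 (1.5 equiv), DMF (cat.), CH2Cl2, 0 → 23 °C; evaporate; CH3CHN2 (3 equiv; from N-ethyl-N-nitrosourea, KOH, Et2O/H2O, 0 °C, dried over KOH), Et2O/THF, −20 → 0 °C
Reagents that add atoms: oxalyl chloride (chlorine of 9), O=C(Cl)C(Cl)=O; diazoethane (made from N-ethyl-N-nitrosourea, CCN(N=O)C(N)=O), CC=[N+]=[N-]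
Why: Acylation of a diazoalkane by an acid chloride (Arndt–Eistert-type diazo ketone synthesis), with excess diazoethane trapping HCl as chloroethane so that no chloro ketone forms, and with acylation at low temperature expected to be faster than any reaction at the ring.

Step 8
Reactants: 11 propyne
Product: 14 triisopropyl(prop-1-yn-1-yloxy)silane, via propynyllithium 12 (not isolated), via lithium propynolate 13 (not isolated)
Conditions: LiN(SiMe3)2 (1.05 equiv), THF, −78 °C; add to tBuOOLi (from tBuOOH and LiN(SiMe3)2, 1.0 equiv each, THF, −78 °C), −78 → 0 °C; iPr3SiOTf (1.1 equiv), −78 → 0 °C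
Reagents that add atoms: lithium bis(trimethylsilyl)amide (lithium of 12 and 13), [Li+].C[Si](C)(C)[N-][Si](C)(C)C; tert-butyl hydroperoxide (oxygen), CC(C)(C)OO; triisopropylsilyl trifluoromethanesulfonate (silyl group), CC(C)[Si](OS(=O)(=O)C(F)(F)F)(C(C)C)C(C)C
Why: Oxidation of prop-1-yn-1-yllithium 12 by tBuOOLi gives ynolate 13, and O-silylation with the bulky silyl triflate gives a siloxyalkyne stable enough to purify, which is the known oxidation–silylation route to 1-siloxy-1-alkynes.

Step 9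
Reactants: 10 6-(2-diazopropanoyl)-3-methoxy-2-[3,4,5-tris(benzyloxy)phenyl]-4H-pyran-4-one; 14 triisopropyl(prop-1-yn-1-yloxy)silane
Product: 19 5-hydroxy-3-methoxy-6,8-dimethyl-7-(triisopropylsilyloxy)-2-[3,4,5-tris(benzyloxy)phenyl]-4H-chromen-4-one, via methyl pyranyl ketene 15 (not isolated), via cyclobutenone 16 (not isolated), via dienylketene 17 (not isolated), via cyclohexadienone 18 (not isolated)
Conditions: 14 (2 equiv), ClCH2CH2Cl (degassed), hν (450 nm LED), 25 °C until N2 evolution ends; then 80 °C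
Reagents that add atoms: none
Why: Blue light excites only the diazo ketone, which loses N2 with 1,2-shift of the pyranyl group (Wolff rearrangement) to ketene 15; [2+2] cycloaddition with 14 gives cyclobutenone 16, thermal conrotatory 4π opening gives dienylketene 17, disrotatory 6π electrocyclisation onto C4a gives 18, and enolisation of its doubly activated C4a–H gives phenol 19. The closest known reaction type is the second-generation Danheiser benzannulation of α,β-unsaturated or heteroaryl diazo ketones with siloxyalkynes. Ring A is closed by the 6π electrocyclisation that forms C4a–C5, after the Wolff shift has made C8–C8a and the cycloaddition C5–C6 and C7–C8; no stereocentre remains, since the centres of 16 and 18 are lost on ring opening and aromatisation. The step needs regioselective cycloaddition, secured by polarisation: the methyl-bearing alkyne carbon, made nucleophilic by the siloxy oxygen, bonds to the electrophilic ketene carbonyl carbon, which places OSi at C7 and OH at C5. It also needs closure at one site only, secured because C8a carries O1 on its other side and the weakly aromatic C4a=C8a bond reacts as an alkene; opening of 16 is reversible, so material that opens with the pyranyl group outward returns and drains through the (3E) isomer. The new C5 hydroxyl is tied to the C4 carbonyl by a hydrogen bond, which shields it from acylation by ketene 15.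

Step 10
Reactants: 19 5-hydroxy-3-methoxy-6,8-dimethyl-7-(triisopropylsilyloxy)-2-[3,4,5-tris(benzyloxy)phenyl]-4H-chromen-4-one
Product: 20 5,7-dihydroxy-3-methoxy-6,8-dimethyl-2-[3,4,5-tris(benzyloxy)phenyl]-4H-chromen-4-one
Conditions: Bu4NF (1.2 equiv), AcOH (1.2 equiv), THF, 0 → 23 °C
Reagents that add atoms: none
Why: Fluoride-mediated cleavage of an aryl silyl ether, buffered with AcOH so that the C7 phenoxide does not sit in basic solution, leaves the benzyl and methyl ethers untouched.

Step 11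
Reactants: 20 5,7-dihydroxy-3-methoxy-6,8-dimethyl-2-[3,4,5-tris(benzyloxy)phenyl]-4H-chromen-4-one
Product: 21 5,7-dihydroxy-3-methoxy-6,8-dimethyl-2-(3,4,5-trihydroxyphenyl)-4H-chromen-4-one (6,8-di-C-methylmyricetin 3-methyl ether)
Conditions: H2 (1 atm), Pd/C (palladium on carbon, 10 wt %), THF/MeOH, 23 °C; filtration under argon
Reagents that add atoms: none
Why: Hydrogenolysis of three aryl benzyl ethers under neutral conditions, routine for flavonols, should leave the C2=C3 bond and the C3 methyl ether intact and releases the air-sensitive pyrogallol unit only at the end.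

Compound list
1 | comenic acid (5-hydroxy-4-oxo-4H-pyran-2-carboxylic acid) | O=C(O)c1cc(=O)c(O)co1 | starting material
2 | 6-bromo-5-hydroxy-4-oxo-4H-pyran-2-carboxylic acid | O=C(O)c1cc(=O)c(O)c(Br)o1 | intermediate
3 | methyl 6-bromo-5-methoxy-4-oxo-4H-pyran-2-carboxylate | COC(=O)c1cc(=O)c(OC)c(Br)o1 | intermediate
4 | 5-bromobenzene-1,2,3-triol (5-bromopyrogallol) | Oc1cc(Br)cc(O)c1O | starting material
5 | 1,2,3-tris(benzyloxy)-5-bromobenzene | Brc1cc(OCc2ccccc2)c(OCc2ccccc2)c(OCc2ccccc2)c1 | intermediate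
6 | 4,4,5,5-tetramethyl-2-[3,4,5-tris(benzyloxy)phenyl]-1,3,2-dioxaborolane | CC1(C)OB(c2cc(OCc3ccccc3)c(OCc3ccccc3)c(OCc3ccccc3)c2)OC1(C)C | intermediate
7 | methyl 5-methoxy-4-oxo-6-[3,4,5-tris(benzyloxy)phenyl]-4H-pyran-2-carboxylate | COC(=O)c1cc(=O)c(OC)c(-c2cc(OCc3ccccc3)c(OCc3ccccc3)c(OCc3ccccc3)c2)o1 | intermediate
8 | 5-methoxy-4-oxo-6-[3,4,5-tris(benzyloxy)phenyl]-4H-pyran-2-carboxylic acid | OC(=O)c1cc(=O)c(OC)c(-c2cc(OCc3ccccc3)c(OCc3ccccc3)c(OCc3ccccc3)c2)o1 | intermediate
9 | 5-methoxy-4-oxo-6-[3,4,5-tris(benzyloxy)phenyl]-4H-pyran-2-carbonyl chloride | ClC(=O)c1cc(=O)c(OC)c(-c2cc(OCc3ccccc3)c(OCc3ccccc3)c(OCc3ccccc3)c2)o1 | intermediate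
10 | 6-(2-diazopropanoyl)-3-methoxy-2-[3,4,5-tris(benzyloxy)phenyl]-4H-pyran-4-one | COc1c(-c2cc(OCc3ccccc3)c(OCc3ccccc3)c(OCc3ccccc3)c2)oc(C(=O)C(C)=[N+]=[N-])cc1=O | intermediate
11 | propyne | CC#C | starting material
12 | prop-1-yn-1-yllithium | [Li]C#CC | intermediate
13 | lithium prop-1-yn-1-olate | [Li+].CC#C[O-] | intermediate
14 | triisopropyl(prop-1-yn-1-yloxy)silane | CC#CO[Si](C(C)C)(C(C)C)C(C)C | intermediate
15 | 2-{5-methoxy-4-oxo-6-[3,4,5-tris(benzyloxy)phenyl]-4H-pyran-2-yl}prop-1-en-1-one (methyl pyranyl ketene) | CC(=C=O)c1cc(=O)c(OC)c(-c2cc(OCc3ccccc3)c(OCc3ccccc3)c(OCc3ccccc3)c2)o1 | intermediate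
16 | racemic 4-{5-methoxy-4-oxo-6-[3,4,5-tris(benzyloxy)phenyl]-4H-pyran-2-yl}-2,4-dimethyl-3-(triisopropylsilyloxy)cyclobut-2-en-1-one | CC1=C(O[Si](C(C)C)(C(C)C)C(C)C)C(C)(c2cc(=O)c(OC)c(-c3cc(OCc4ccccc4)c(OCc4ccccc4)c(OCc4ccccc4)c3)o2)C1=O | intermediate
17 | (3E)-4-{5-methoxy-4-oxo-6-[3,4,5-tris(benzyloxy)phenyl]-4H-pyran-2-yl}-2-methyl-3-(triisopropylsilyloxy)penta-1,3-dien-1-one | CC(=C=O)/C(O[Si](C(C)C)(C(C)C)C(C)C)=C(/C)c1cc(=O)c(OC)c(-c2cc(OCc3ccccc3)c(OCc3ccccc3)c(OCc3ccccc3)c2)o1 | intermediate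
18 | racemic 3-methoxy-6,8-dimethyl-7-(triisopropylsilyloxy)-2-[3,4,5-tris(benzyloxy)phenyl]-4aH-chromene-4,5-dione | COC1=C(c2cc(OCc3ccccc3)c(OCc3ccccc3)c(OCc3ccccc3)c2)OC2=C(C)C(O[Si](C(C)C)(C(C)C)C(C)C)=C(C)C(=O)C2C1=O | intermediate
19 | 5-hydroxy-3-methoxy-6,8-dimethyl-7-(triisopropylsilyloxy)-2-[3,4,5-tris(benzyloxy)phenyl]-4H-chromen-4-one | COc1c(-c2cc(OCc3ccccc3)c(OCc3ccccc3)c(OCc3ccccc3)c2)oc2c(C)c(O[Si](C(C)C)(C(C)C)C(C)C)c(C)c(O)c2c1=O | intermediate
20 | 5,7-dihydroxy-3-methoxy-6,8-dimethyl-2-[3,4,5-tris(benzyloxy)phenyl]-4H-chromen-4-one | COc1c(-c2cc(OCc3ccccc3)c(OCc3ccccc3)c(OCc3ccccc3)c2)oc2c(C)c(O)c(C)c(O)c2c1=O | intermediate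
21 | 5,7-dihydroxy-3-methoxy-6,8-dimethyl-2-(3,4,5-trihydroxyphenyl)-4H-chromen-4-one (6,8-di-C-methylmyricetin 3-methyl ether) | COc1c(-c2cc(O)c(O)c(O)c2)oc2c(C)c(O)c(C)c(O)c2c1=O | target

Total step count: 11.
Longest linear sequence: 8 steps (1, 2, 5, 6, 7, 9, 10, 11 from comenic acid; the branch from 5-bromopyrogallol through 3, 4, 5 is equally long).

Steps most likely to fail

Step 9. After loss of nitrogen, a 1,2-hydride shift from the methyl group to a vinyl ketone, or light-driven isomerisation of the pyranone, may outrun the Wolff rearrangement, so that too little ketene 15 meets the alkyne. The fallback makes ketene 15 by dehydrochlorination, without a diazo ketone or light at the ring-forming stage; it sets out from acid chloride 9 and comes back at 19. Acid chloride 9 with CH2N2 (Et2O, 0 °C) should give 6-(2-diazoacetyl)-3-methoxy-2-[3,4,5-tris(benzyloxy)phenyl]-4H-pyran-4-one F1. Silver-promoted Wolff rearrangement of this terminal diazo ketone (PhCO2Ag, Et3N, MeOH; Arndt–Eistert homologation) should give methyl 2-{5-methoxy-4-oxo-6-[3,4,5-tris(benzyloxy)phenyl]-4H-pyran-2-yl}acetate F2. Deprotonation with LiN(SiMe3)2 (1 equiv, THF, −78 °C) and MeI should give racemic methyl 2-{5-methoxy-4-oxo-6-[3,4,5-tris(benzyloxy)phenyl]-4H-pyran-2-yl}propanoate F3. LiOH at 0 °C should give racemic 2-{5-methoxy-4-oxo-6-[3,4,5-tris(benzyloxy)phenyl]-4H-pyran-2-yl}propanoic acid F4, and (COCl)2 with catalytic DMF the racemic 2-{5-methoxy-4-oxo-6-[3,4,5-tris(benzyloxy)phenyl]-4H-pyran-2-yl}propanoyl chloride F5. Slow addition of Et3N to F5 and 14 in toluene at 23 °C generates 15, which is trapped as 16; heating to 80–110 °C then carries 16 through 17 and 18 to 19.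

Step 7. Diazoethane may add as a 1,3-dipole across the electron-poor C5=C6 bond of the pyranone, or the diazo ketone may be captured by HCl as a chloro ketone. The fallback installs the diazo group by deacylative diazo transfer; it sets out from acid chloride 9 and comes back at 10. Acid chloride 9 with MeNH(OMe)·HCl and Et3N (CH2Cl2, 0 °C) should give N,5-dimethoxy-N-methyl-4-oxo-6-[3,4,5-tris(benzyloxy)phenyl]-4H-pyran-2-carboxamide F6. EtMgBr (1.2 equiv, THF, −78 °C) should give 3-methoxy-6-propanoyl-2-[3,4,5-tris(benzyloxy)phenyl]-4H-pyran-4-one F7 through the stable chelated adduct. LiN(SiMe3)2 followed by CF3CO2CH2CF3 (THF, −78 °C) should give racemic 4,4,4-trifluoro-1-{5-methoxy-4-oxo-6-[3,4,5-tris(benzyloxy)phenyl]-4H-pyran-2-yl}-2-methylbutane-1,3-dione F8, which is used crude. MsN3, Et3N and H2O in MeCN then transfer the diazo group with loss of the trifluoroacetyl group and give 10.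

Step 5. Attack of the basic aqueous phase at C6 of bromide 3 (addition–elimination) and at the ester may be faster than transmetalation from boron. The fallback is a base-free Negishi coupling; it sets out from bromide 5 and comes back at 7, and step 4 is then not needed. Bromide 5 with n-BuLi (THF, −78 °C) should give [3,4,5-tris(benzyloxy)phenyl]lithium F9, and ZnCl2 converts it into [3,4,5-tris(benzyloxy)phenyl]zinc chloride F10. Coupling of F10 with 3 under Pd(PPh3)4 (THF, 23 → 50 °C) should give 7 without any added base.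

Further compounds
F1 | step 9 | 6-(2-diazoacetyl)-3-methoxy-2-[3,4,5-tris(benzyloxy)phenyl]-4H-pyran-4-one | [N-]=[N+]=CC(=O)c1cc(=O)c(OC)c(-c2cc(OCc3ccccc3)c(OCc3ccccc3)c(OCc3ccccc3)c2)o1
F2 | step 9 | methyl 2-{5-methoxy-4-oxo-6-[3,4,5-tris(benzyloxy)phenyl]-4H-pyran-2-yl}acetate | COC(=O)Cc1cc(=O)c(OC)c(-c2cc(OCc3ccccc3)c(OCc3ccccc3)c(OCc3ccccc3)c2)o1
F3 | step 9 | racemic methyl 2-{5-methoxy-4-oxo-6-[3,4,5-tris(benzyloxy)phenyl]-4H-pyran-2-yl}propanoate | COC(=O)C(C)c1cc(=O)c(OC)c(-c2cc(OCc3ccccc3)c(OCc3ccccc3)c(OCc3ccccc3)c2)o1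
F4 | step 9 | racemic 2-{5-methoxy-4-oxo-6-[3,4,5-tris(benzyloxy)phenyl]-4H-pyran-2-yl}propanoic acid | OC(=O)C(C)c1cc(=O)c(OC)c(-c2cc(OCc3ccccc3)c(OCc3ccccc3)c(OCc3ccccc3)c2)o1
F5 | step 9 | racemic 2-{5-methoxy-4-oxo-6-[3,4,5-tris(benzyloxy)phenyl]-4H-pyran-2-yl}propanoyl chloride | ClC(=O)C(C)c1cc(=O)c(OC)c(-c2cc(OCc3ccccc3)c(OCc3ccccc3)c(OCc3ccccc3)c2)o1
F6 | step 7 | N,5-dimethoxy-N-methyl-4-oxo-6-[3,4,5-tris(benzyloxy)phenyl]-4H-pyran-2-carboxamide | CON(C)C(=O)c1cc(=O)c(OC)c(-c2cc(OCc3ccccc3)c(OCc3ccccc3)c(OCc3ccccc3)c2)o1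
F7 | step 7 | 3-methoxy-6-propanoyl-2-[3,4,5-tris(benzyloxy)phenyl]-4H-pyran-4-one | CCC(=O)c1cc(=O)c(OC)c(-c2cc(OCc3ccccc3)c(OCc3ccccc3)c(OCc3ccccc3)c2)o1
F8 | step 7 | racemic 4,4,4-trifluoro-1-{5-methoxy-4-oxo-6-[3,4,5-tris(benzyloxy)phenyl]-4H-pyran-2-yl}-2-methylbutane-1,3-dione | CC(C(=O)C(F)(F)F)C(=O)c1cc(=O)c(OC)c(-c2cc(OCc3ccccc3)c(OCc3ccccc3)c(OCc3ccccc3)c2)o1
F9 | step 5 | [3,4,5-tris(benzyloxy)phenyl]lithium | [Li]c1cc(OCc2ccccc2)c(OCc2ccccc2)c(OCc2ccccc2)c1
F10 | step 5 | [3,4,5-tris(benzyloxy)phenyl]zinc chloride | Cl[Zn]c1cc(OCc2ccccc2)c(OCc2ccccc2)c(OCc2ccccc2)c1
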